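**Assumption:** confluentic acid has no stereocentre and no stereogenic double bond, so the constitution given is the single compound to be made; all six starting materials are taken as catalogue items.

## Retrosynthetic overview

1. Target ⇒ its tert-butyl ester; the ester is cleaved last by acidolysis.
2. Depside C(aryl)–O bond ⇒ A-ring keto salicylic acid (used as a carboxylate O-nucleophile) + the C4–H bond of tert-butyl 2-methoxy-6-pentylbenzoate (through a boronate made in the flask).
3. A-ring acid ⇒ ortho-selective O-demethylation and lateral acylation of 2,4-dimethoxy-6-methylbenzoic acid with a hexanoyl Weinreb amide.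
4. B-ring arene ⇒ O-tert-butylation and lateral butylation of 2-methoxy-6-methylbenzoic acid.
5. Rings: both benzene rings are bought. The only ring formed is a transient isocoumarin lactone in the A-ring demethylation step, opened again in the same flask.

## Route

Step 1
Reactants: 1 2,4-dimethoxy-6-methylbenzoic acid; 2 N-methoxy-N-methylhexanamide
Product: 3 2,4-dimethoxy-6-(2-oxoheptyl)benzoic acid
Conditions: LDA (2.2 equiv), THF, −78 → 0 °C; then 2 (1.1 equiv), −78 °C → rt; cold 1 M HCl to pH 3
Reagents that add atoms: N-methoxy-N-methylhexanamide (2), CCCCCC(=O)N(C)OC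
Why: Lateral (benzylic) lithiation of the lithium o-toluate gives a dianion that adds once to the Weinreb amide, whose chelated tetrahedral adduct releases the ketone only on quench (Weinreb ketone synthesis), so there is no over-addition.

Step 2
Reactants: 3 2,4-dimethoxy-6-(2-oxoheptyl)benzoic acid
Product: 5 2-hydroxy-4-methoxy-6-(2-oxoheptyl)benzoic acid, via hydroxyisocoumarin 4 (not isolated)
Conditions: BCl3 (3 equiv), CH2Cl2, −78 °C → rt; evaporate; 2 M KOH, EtOH–H2O, 60 °C; cold 1 M HCl to pH 2–3, extract at 0 °C
Reagents that add atoms: potassium hydroxide (aqueous), [K+].[OH-]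
Why: BCl3 held between the carboxyl group and the ortho methoxy oxygen cleaves only that ether (chelation-controlled Lewis-acid O-demethylation), the acyloxyboron formed is trapped by the side-chain enol as enol lactone 4, and hydroxide then opens 4 to the keto acid (lactone saponification).

Step 3
Reactants: 6 2-methoxy-6-methylbenzoic acid; 7 1-iodobutane
Product: 8 2-methoxy-6-pentylbenzoic acid
Conditions: LDA (2.2 equiv), THF, −78 → 0 °C; then 7 (1.2 equiv), −78 °C → rt; 1 M HCl
Reagents that add atoms: 1-iodobutane (7), CCCCI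
Why: The o-toluate dianion from lateral lithiation is alkylated at the benzylic carbon by the primary iodide (SN2 alkylation of a metalated toluic acid).

Step 4
Reactants: 8 2-methoxy-6-pentylbenzoic acid; 9 tert-butyl 2,2,2-trichloroacetimidate
Product: 10 tert-butyl 2-methoxy-6-pentylbenzoate
Conditions: 9 (2 equiv), BF3·OEt2 (5 mol%), CH2Cl2–cyclohexane, rt
Reagents that add atoms: tert-butyl 2,2,2-trichloroacetimidate (9), CC(C)(C)OC(=N)C(Cl)(Cl)Cl
Why: Acid-catalysed imidate O-alkylation delivers a tert-butyl cation to the carboxyl oxygen, so the di-ortho-substituted acyl carbon never has to be attacked.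

Step 5
Reactants: 10 tert-butyl 2-methoxy-6-pentylbenzoate; 11 bis(pinacolato)diboron; 5 2-hydroxy-4-methoxy-6-(2-oxoheptyl)benzoic acid
Product: 13 tert-butyl 4-{[2-hydroxy-4-methoxy-6-(2-oxoheptyl)benzoyl]oxy}-2-methoxy-6-pentylbenzoate, via arylboronate 12 (not isolated)
Conditions: 10 (1.3 equiv), 11 (1.3 equiv), [Ir(OMe)(cod)]2 (1.5 mol%), dtbpy (3 mol%), THF, 80 °C; evaporate volatiles; then 5 (1.0 equiv), Cu(OTf)2 (30 mol%), pyridine (2 equiv), 4 Å MS, MeCN, dry air, 50 °C
Reagents that add atoms: none
Why: Proposed new method: a formal C–H acyloxylation in which the sterically controlled Ir(III) tris-boryl catalyst borylates the only ring C–H of 10 without an ortho substituent (C4, para to the ester), and the aryl group of 12 is then passed from boron to a Cu(II) carboxylate of 5, oxidised to an aryl–Cu(III) carboxylate and released by C(aryl)–O reductive elimination, so the acid of 5 acts only as an O-nucleophile and is never made an acyl electrophile that its own ketone enol could trap as isocoumarin 4, while pyridine deprotonates the carboxyl group (pKa about 3) but not the hydrogen-bonded phenol; the closest known reactions are the one-pot Ir C–H borylation/Cu Chan–Lam amination or etherification of arenes and the Cu(OTf)2-mediated Chan–Lam O-arylation of simple carboxylic acids with arylboronic acids, neither shown for an ArBpin made in situ together with a free salicylic acid that carries an enolisable ketone.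

Step 6
Reactants: 13 tert-butyl 4-{[2-hydroxy-4-methoxy-6-(2-oxoheptyl)benzoyl]oxy}-2-methoxy-6-pentylbenzoate
Product: 14 confluentic acid
Conditions: TFA–CH2Cl2 (1:4), iPr3SiH (3 equiv), 0 °C → rt
Reagents that add atoms: none
Why: Acidolysis of the tert-butyl ester by alkyl–oxygen cleavage (AAL1) is insensitive to the hindered acyl carbon and leaves the aryl ester, ketone and methyl ethers alone, while the silane reduces the tert-butyl cation before it can alkylate the electron-rich A ring.

## Compound list

1 | 2,4-dimethoxy-6-methylbenzoic acid (achiral) | Cc1cc(OC)cc(OC)c1C(=O)O | starting material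
2 | N-methoxy-N-methylhexanamide (achiral) | CCCCCC(=O)N(C)OC | starting material
3 | 2,4-dimethoxy-6-(2-oxoheptyl)benzoic acid (achiral) | CCCCCC(=O)Cc1cc(OC)cc(OC)c1C(=O)O | intermediate
4 | 8-hydroxy-6-methoxy-3-pentyl-1H-isochromen-1-one (achiral) | CCCCCC1=Cc2cc(OC)cc(O)c2C(=O)O1 | intermediate
5 | 2-hydroxy-4-methoxy-6-(2-oxoheptyl)benzoic acid (achiral) | CCCCCC(=O)Cc1cc(OC)cc(O)c1C(=O)O | intermediate
6 | 2-methoxy-6-methylbenzoic acid (achiral) | Cc1cccc(OC)c1C(=O)O | starting material
7 | 1-iodobutane | CCCCI | starting material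
8 | 2-methoxy-6-pentylbenzoic acid (achiral) | CCCCCc1cccc(OC)c1C(=O)O | intermediate
9 | tert-butyl 2,2,2-trichloroacetimidate | CC(C)(C)OC(=N)C(Cl)(Cl)Cl | starting material
10 | tert-butyl 2-methoxy-6-pentylbenzoate (achiral) | CCCCCc1cccc(OC)c1C(=O)OC(C)(C)C | intermediate
11 | bis(pinacolato)diboron | CC1(C)OB(OC1(C)C)B1OC(C)(C)C(C)(C)O1 | starting material
12 | tert-butyl 2-methoxy-6-pentyl-4-(4,4,5,5-tetramethyl-1,3,2-dioxaborolan-2-yl)benzoate (achiral) | CCCCCc1cc(B2OC(C)(C)C(C)(C)O2)cc(OC)c1C(=O)OC(C)(C)C | intermediate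
13 | tert-butyl 4-{[2-hydroxy-4-methoxy-6-(2-oxoheptyl)benzoyl]oxy}-2-methoxy-6-pentylbenzoate (achiral) | CCCCCC(=O)Cc1cc(OC)cc(O)c1C(=O)Oc1cc(CCCCC)c(C(=O)OC(C)(C)C)c(OC)c1 | intermediate
14 | confluentic acid, 4-{[2-hydroxy-4-methoxy-6-(2-oxoheptyl)benzoyl]oxy}-2-methoxy-6-pentylbenzoic acid (achiral) | CCCCCC(=O)Cc1cc(OC)cc(O)c1C(=O)Oc1cc(CCCCC)c(C(=O)O)c(OC)c1 | target

## Step count and risks

Total steps: 6. Longest linear sequence: 4 steps (1 → 3 → 5 → 13 → 14, or equally 6 → 8 → 10 → 13 → 14).

**Step 5 (the proposed new step).** It can fail through slow boron-to-copper transfer from the pinacol boronate, O-arylation of the phenol of 5, copper/air oxidation of the ArCH2C(=O) methylene, or protodeboronation. The fallback uses known chemistry only. It sets out from 10 and comes back at 13. Compound 10 is borylated as before to 12, and the crude boronate is oxidised in the same flask with aqueous Oxone in acetone to the phenol tert-butyl 4-hydroxy-2-methoxy-6-pentylbenzoate F1. F1 is then condensed with acid 5 by DCC in toluene at rt without any amine base (the classical depside condensation), which gives 13.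

**Step 2.** It can fail through cleavage of the second methyl ether, side reactions of the keto acid with BCl3, or loss of 5 on acidification by re-lactonisation or decarboxylation. The fallback sets the phenol free before the side chain exists and carries it masked. It sets out from 1 and comes back at 5. BCl3 in CH2Cl2 converts 1 into 2-hydroxy-4-methoxy-6-methylbenzoic acid F2. Acetone with TFAA/TFA turns F2 into the acetonide 7-methoxy-2,2,5-trimethyl-4H-1,3-benzodioxin-4-one F3. Lateral lithiation of F3 with LDA at −78 °C and addition of 2 gives 7-methoxy-2,2-dimethyl-5-(2-oxoheptyl)-4H-1,3-benzodioxin-4-one F4. Aqueous KOH in DMSO followed by cold acid opens F4 to 5.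

**Step 6.** Acid may enolise the ketone and close the isocoumarin with loss of the B-ring phenol, or the tert-butyl cation may alkylate the A ring. The fallback replaces acidolysis by fluoride cleavage of a silyl ester. It sets out from 8 and comes back at 14. TIPSCl and Et3N in CH2Cl2 give triisopropylsilyl 2-methoxy-6-pentylbenzoate F5. Under the conditions of step 5, F5 is borylated to triisopropylsilyl 2-methoxy-6-pentyl-4-(4,4,5,5-tetramethyl-1,3,2-dioxaborolan-2-yl)benzoate F6 (not isolated), which couples with 5 to give triisopropylsilyl 4-{[2-hydroxy-4-methoxy-6-(2-oxoheptyl)benzoyl]oxy}-2-methoxy-6-pentylbenzoate F7. HF·pyridine in THF at 0 °C then frees 14.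

## Further compounds

F1 | step 5 | tert-butyl 4-hydroxy-2-methoxy-6-pentylbenzoate | CCCCCc1cc(O)cc(OC)c1C(=O)OC(C)(C)C
F2 | step 2 | 2-hydroxy-4-methoxy-6-methylbenzoic acid | Cc1cc(OC)cc(O)c1C(=O)O
F3 | step 2 | 7-methoxy-2,2,5-trimethyl-4H-1,3-benzodioxin-4-one | Cc1cc(OC)cc2OC(C)(C)OC(=O)c12
F4 | step 2 | 7-methoxy-2,2-dimethyl-5-(2-oxoheptyl)-4H-1,3-benzodioxin-4-one | CCCCCC(=O)Cc1cc(OC)cc2OC(C)(C)OC(=O)c12
F5 | step 6 | triisopropylsilyl 2-methoxy-6-pentylbenzoate | CCCCCc1cccc(OC)c1C(=O)O[Si](C(C)C)(C(C)C)C(C)C
F6 | step 6 | triisopropylsilyl 2-methoxy-6-pentyl-4-(4,4,5,5-tetramethyl-1,3,2-dioxaborolan-2-yl)benzoate | CCCCCc1cc(B2OC(C)(C)C(C)(C)O2)cc(OC)c1C(=O)O[Si](C(C)C)(C(C)C)C(C)C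
F7 | step 6 | triisopropylsilyl 4-{[2-hydroxy-4-methoxy-6-(2-oxoheptyl)benzoyl]oxy}-2-methoxy-6-pentylbenzoate | CCCCCC(=O)Cc1cc(OC)cc(O)c1C(=O)Oc1cc(CCCCC)c(C(=O)O[Si](C(C)C)(C(C)C)C(C)C)c(OC)c1
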